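## The problem

Target 30 is a trans-fused hydroazulene: a cyclopentane and a cycloheptane share the C3a–C8a bond, and seven of the ten ring carbons are stereocentres (the C1–C2 epoxide with its C2 methyl, the ring fusion, the C4 isopropyl, the C5 isovanillate and the C7 methyl carbinol). The isopropyl group and every oxygen substituent lie on the face of H-3a (β), whereas H-8a is α, so the ring fusion has to be set against the face on which all potential directing groups sit. Once C3a is fixed, C4 (epimerisable next to a C5 carbonyl), C5 (hydride anti to the isopropyl group) and the epoxide (delivery from the C7 hydroxyl) can be derived from it. C7, in contrast, is a fully substituted carbinol that cannot be corrected later, and C8a has no handle of its own. The end of the synthesis must be gentle: the trisubstituted epoxide and the tertiary alcohol are acid-labile, the aryl ester and free phenol are sensitive to base and oxidants, and a C7 oxygen that becomes allylic on the way ionises easily. The enabling feature is the 1,3-relationship of the two oxygenated carbons of the seven-membered ring. C5 is the centre of a three-carbon unit C4–C5–C6. C7, which bears methyl and oxygen, is the terminus of a four-carbon unit C3a–C8a–C8–C7 whose other end is a ring-fusion carbon. This is the retron of an oxyallyl cation adding across the silyl dienol ether of a cyclopentenyl methyl ketone, which closes the seven-membered ring and sets C3a, C4 and C7 in one operation.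

## Retrosynthesis

**Epoxide and phenol last.** The O–Si bond of the phenol and the two C–O bonds of the epoxide are cut first (30 to 29 to 28). Placing the epoxide at the end keeps the most acid-labile group out of every earlier step and lets the free C7 hydroxyl of 28 deliver the oxidant to the β face; epoxidising before the ester is in place would expose it to acylation and fluoride steps. The forward reaction must put oxygen on the face syn to the C7 hydroxyl.

**Ester.** The C5–O acyl bond is cut to diol 24 and the protected acid 27, which comes from isovanillic acid 25. The alternative of carrying the aroyl group from an earlier stage is ruled out by the dissolving-metal and Grignard steps. The forward reaction only has to distinguish a secondary from a tertiary hydroxyl.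

**C2 methyl and C8a hydrogen.** The C2–CH3 bond is cut to enol triflate 22, and the C8a–H bond together with the triflate oxygen leads back to enone 20 by way of the diol's bis-silyl ether 23. Against the neighbouring option (methyl addition to a saturated C2 ketone and dehydration, which gives alkene regioisomers), reduction of the enone gives the C1=C2 enolate regiospecifically. The forward reaction is asked to protonate C8a on the α face.

**Enone and C5 carbinol.** Enone 20 comes from ketal 18 by hydrolysis and migration of the C8=C8a double bond into conjugation. Silyl ether 18 comes from alcohol 17, and 17 from ketone 16 by reduction cis to the isopropyl group. These are functional-group changes only, but they turn the alkene left by the ring-forming step into the handle for C8a and C2.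

**Key disconnection.** The bonds C3a–C4 and C6–C7 of 16 are cut, giving silyl dienol ether 12 and chloroketone 15. Cuts through C4–C5 or C5–C6 (aldol or acylation closures) or at C8=C8a (metathesis) leave one long chain and set the stereocentres one at a time. The (4+3) cut divides the ring into two fragments of similar size and creates C3a, C4 and C7 together. The forward reaction must join C3a to the isopropyl-bearing terminus, keep the C7 oxygen cis to H-3a and distinguish the two faces of the diene. The first two demands are answered by the polarity of the partners and the (Z)-geometry of 12. The third is not entrusted to a chiral promoter: the ketal of 12 is made from (2R,3R)-butane-2,3-diol 6, so the two facial adducts are diastereomers and 16 can be isolated stereochemically pure.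

**Diene.** Dienol ether 12 comes from ketone 11 by soft enolisation, 11 from alcohol 10 by oxidation, and 10 from acyclic diene 9 by cutting the C3a=C8a double bond (ring-closing metathesis). Olefination of a cyclopentanone, or deconjugation of an enone, would leave the position of this double bond ambiguous; metathesis fixes it.

**Building blocks.** Alcohol 9 is cut at C7–C8 into allylic chloride 7 and acetaldehyde 8 (Barbier allylation). Ketal 7 comes from dithiane 5 and diol 6, and 5 from 1,3-dithiane 1, allyl bromide 2 and 3-chloro-2-(chloromethyl)prop-1-ene 3 by two acyl-anion alkylations. Chloroketone 15 is cut at the acyl carbon into isobutylmagnesium bromide 13 and Weinreb amide 14. All are commercial.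

## Roads not taken

Alternative 1: The C3a–C8a bond is cut, and the seven-membered carbocycle is traced to a seven-membered lactone cut out of a chiral-pool cyclohexenone. In the forward key step KN(SiMe3)2 and Me3SiCl give the silyl ketene acetal, and a boat [3,3] shift (Ireland–Claisen ring contraction) forms C3a–C8a, cleaves C7–O and gives cycloheptene acid A1. Merits: the absolute configuration comes from the chiral pool, the sigmatropic step is stereospecific and of a well-known type, and C4 and C5 are already in place. Weak points for this target: the C7 oxygen is lost in the key step and has to be put back by a regio- and face-selective hydration of the C7=C8 alkene; C3a is formed as the wrong epimer; and the five-membered ring (C2, its methyl and the C1–C2 unsaturation) still has to be built from the carboxyl and the CH2O arm. In enantiocontrol and in precedent for the key step this road is better than the chosen one. The chosen plan sets against it that both rings and the C7 carbinol are present directly after the key step, and that the endgame needs no second ring construction.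

Alternative 2: The bonds C8a–C3a, C1–C2 and C2–C3 are cut, leading to acyclic allene-yne A2. In the forward key step [Rh(CO)2Cl]2 under CO joins the alkyne, the distal allene double bond and CO (allenic Pauson–Khand reaction), closing both rings at once to dienone A3. Merits: a known reaction type for bicyclo[5.3.0] dienones, both rings in one step, C5 and C7 brought in from acyclic asymmetric chemistry, and a C2 ketone with the C1=C8a enone that the chosen endgame also uses. Weak points: A3 has a tetrasubstituted C3a=C4 double bond, so C3a, C4 and C8a must all be created afterwards by reducing a cross-conjugated dienone with 1,4- versus 1,6-selectivity and the trans ring fusion at stake; the 1,1-disubstituted allene next to a silyloxy stereocentre and the 1,3-related tertiary carbinol make A2 laborious. The key step is better precedented than the one chosen here. The chosen plan sets against it that C3a, C4 and C7 come out of the ring-forming step with defined relative configuration, leaving only C8a to a reduction.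

Alternative 3: The C5–C6 bond is cut, leading to cyclopentenyl aldehyde A4, which carries a 2-methylallyl group on C8a. In the forward key step Me2AlCl promotes an intramolecular carbonyl-ene reaction that forms C5–C6, sets the C5 carbinol and leaves an exocyclic methylene on C7 (alcohol A5). Merits: a known reaction type, the C1=C2 alkene and the trans C3a/C8a relationship are settled before ring closure (so the C8a reduction problem of the chosen plan does not arise), and C5 needs no separate reduction. Weak points: A4 already contains three stereocentres, one of them an epimerisable α-branched aldehyde; seven-membered ene closures are slower than six-membered ones and compete with proton loss; and the C7 methylene must be hydrated face-selectively to the tertiary alcohol in the presence of the trisubstituted C1=C2 alkene, a chemoselectivity problem at the end. This road is better for the ring fusion. The chosen plan sets against it that the C7 carbinol is fixed in the ring-forming step and that the two alkenes never have to be told apart.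

Key step: step 8

Remarks. Locants of all bicyclic compounds follow the hydroazulene skeleton of the target (C1–C2 epoxide carbons, C3, C3a, C4 isopropyl, C5 ester, C6, C7 carbinol, C8, C8a); β is the face that carries H-3a, α the opposite face. Assumption: the two (4+3) adducts that differ in the face of the diene attacked are separable by chromatography, as diastereomeric butane-2,3-diol ketals of β-substituted cyclic ketones generally are; should the intrinsic bias favour the unwanted adduct, the enantiomeric diol is used in step 2 without other change.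

Step 1
Reactants: 1 1,3-dithiane; 2 allyl bromide; 3 3-chloro-2-(chloromethyl)prop-1-ene
Product: 5 2-allyl-2-[2-(chloromethyl)prop-2-en-1-yl]-1,3-dithiane, via 2-allyl-1,3-dithiane 4 (not isolated)
Conditions: nBuLi, THF, −30 °C; 2, −78 → 0 °C; nBuLi, −30 °C; 3 (3 equiv), −78 → 0 °C
Reagents that add atoms: none
Why: Corey–Seebach umpolung: the 2-lithiodithiane is alkylated by allyl bromide and, after a second lithiation, by the allylic dichloride used in excess so that only one chloride is displaced; direct and allylic displacement on 3 give the same product.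

Step 2
Reactants: 5; 6 (2R,3R)-butane-2,3-diol
Product: 7 (4R,5R)-2-allyl-2-[2-(chloromethyl)prop-2-en-1-yl]-4,5-dimethyl-1,3-dioxolane
Conditions: PhI(OCOCF3)2, 6 (5 equiv), MeCN, 0 °C → rt
Reagents that add atoms: none
Why: Oxidative dethioketalisation with a hypervalent iodine reagent in the presence of a 1,2-diol gives the dioxolane directly, so the doubly β,γ-unsaturated ketone is never free to conjugate; the C2-symmetric diol creates no new stereocentre and becomes the resolving auxiliary for step 8.

Step 3
Reactants: 7; 8 acetaldehyde
Product: 9 4-{[(4R,5R)-2-allyl-4,5-dimethyl-1,3-dioxolan-2-yl]methyl}pent-4-en-2-ol (both carbinol epimers)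
Conditions: indium powder, NaI (cat.), DMF, rt
Reagents that add atoms: none
Why: Indium-mediated Barbier allylation of an aldehyde tolerates the ketal and both alkenes; the 2-substituted allyl unit gives one constitution whichever terminus attacks, and the carbinol configuration is irrelevant because it is oxidised in step 5.

Step 4
Reactants: 9
Product: 10 1-[(2R,3R)-2,3-dimethyl-1,4-dioxaspiro[4.4]non-7-en-7-yl]propan-2-ol (both carbinol epimers)
Conditions: RuCl2(=CHPh)(H2IMes)(PCy3) (second-generation Grubbs catalyst, 3 mol%), CH2Cl2, 40 °C
Reagents that add atoms: none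
Why: Ring-closing metathesis of a monosubstituted with a 1,1-disubstituted alkene closes the cyclopentene and fixes the trisubstituted double bond between C8a and C3a without positional ambiguity; the gem-dialkoxy carbon favours closure.

Step 5
Reactants: 10
Product: 11 1-[(2R,3R)-2,3-dimethyl-1,4-dioxaspiro[4.4]non-7-en-7-yl]propan-2-one
Conditions: nPr4N[RuO4] (5 mol%), N-methylmorpholine N-oxide, 4 Å molecular sieves, CH2Cl2, rt
Reagents that add atoms: none
Why: Catalytic perruthenate oxidation is neutral, so the β,γ-unsaturated ketone should not move into conjugation and the ketal is untouched.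

Step 6
Reactants: 11
Product: 12 triethyl{[(Z)-1-((2R,3R)-2,3-dimethyl-1,4-dioxaspiro[4.4]non-7-en-7-yl)prop-1-en-2-yl]oxy}silane (fragment 1)
Conditions: Et3SiOTf, Et3N, Et2O, 0 °C
Reagents that add atoms: triethylsilyl trifluoromethanesulfonate, CC[Si](CC)(CC)OS(=O)(=O)C(F)(F)F
Why: Soft enolisation with silyl triflate and amine removes the doubly activated C8 proton and gives the conjugated dienol ether; the (Z)-isomer (silyloxy cis to the ring, methyl trans) is the usual outcome for ketones RCH2COCH3 under these conditions.

Step 7
Reactants: 13 isobutylmagnesium bromide; 14 2-chloro-N-methoxy-N-methylacetamide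
Product: 15 1-chloro-4-methylpentan-2-one (fragment 2)
Conditions: THF, −78 → 0 °C; 1 M HCl
Reagents that add atoms: none
Why: Weinreb ketone synthesis: the chelated tetrahedral intermediate prevents over-addition, a standard access to chloromethyl ketones.

Step 8
Reactants: 12; 15
Product: 16 (3aS,4S,7S)-4-isopropyl-7-methyl-7-(triethylsilyloxy)-1,3,3a,4,6,7-hexahydroazulene-2,5-dione 2-[(2R,3R)-butane-2,3-diyl] ketal (C8=C8a alkene; H-3a, isopropyl and silyloxy all β)
Conditions: 15 (1.5 equiv), LiClO4 (3 M in Et2O), Et3N (slow addition), 0 °C → rt; chromatographic separation of the two facial diastereomers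
Reagents that add atoms: none
Why: Proposed new method: Et3N enolises 15 towards C4 and Li+-assisted loss of chloride gives the 1-isopropyl-2-oxyallyl cation, whose more substituted, more electrophilic terminus C4 is attacked by the γ-carbon C3a of silyl dienol ether 12, after which the C6 enolate carbon closes on the C7 silyloxycarbenium ion; the closest known reaction type is the Et3N/LiClO4 (4+3) cycloaddition of α-chloroketone-derived oxyallyl cations with furans and open-chain 1,3-dienes, which has not been shown with a silyl dienol ether as the four-carbon partner. The seven-membered ring closes through the second bond C6–C7 in a 7-(enolendo)-exo-trig, Mukaiyama-aldol-type collapse of the zwitterion, which should be fast because the first bond forms from the s-cis diene and holds both termini together. C7 follows from the (Z)-geometry of 12: with the silyloxy group inside, bonding on one face at both diene termini places the C7 oxygen cis to H-3a. C4 is set relative to C3a in the compact transition state and, being α to the new ketone, can equilibrate under Et3N to the isomer with isopropyl trans to C3. The absolute configuration of C3a is carried by the auxiliary: the (2R,3R)-butanediol ketal makes the two facial adducts diastereomers, so 16 should be obtained stereochemically pure by separation whatever the facial bias. Regiochemistry rests on the charge distribution of both partners and on the fact that only the C3a-to-C4 orientation lets the unhindered CH2 terminus C6 make the bond to the fully substituted C7.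

Step 9
Reactants: 16
Product: 17 (3aS,4S,5R,7S)-5-hydroxy-4-isopropyl-7-methyl-7-(triethylsilyloxy)-3,3a,4,5,6,7-hexahydroazulen-2(1H)-one (2R,3R)-butane-2,3-diyl ketal (5β-OH, cis to isopropyl)
Conditions: Li[HB(sBu)3], THF, −78 °C
Reagents that add atoms: none
Why: The bulky trialkylborohydride should attack the C5 carbonyl from the α face, anti to the adjacent β-isopropyl group, giving the 5β-alcohol (substrate-controlled reduction of an α-branched cycloalkanone).

Step 10
Reactants: 17
Product: 18 (3aS,4S,5R,7S)-5-(tert-butyldimethylsilyloxy)-4-isopropyl-7-methyl-7-(triethylsilyloxy)-3,3a,4,5,6,7-hexahydroazulen-2(1H)-one (2R,3R)-butane-2,3-diyl ketal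
Conditions: tBuMe2SiOTf, 2,6-lutidine, CH2Cl2, −78 → 0 °C
Reagents that add atoms: tert-butyldimethylsilyl trifluoromethanesulfonate, CC(C)(C)[Si](C)(C)OS(=O)(=O)C(F)(F)F
Why: Silyl triflate with 2,6-lutidine silylates the hindered secondary alcohol; the resulting ether survives the acid, dissolving-metal and Grignard steps that follow.

Step 11
Reactants: 18
Product: 20 (3aS,4S,5R,7R)-5-(tert-butyldimethylsilyloxy)-4-isopropyl-7-methyl-7-(triethylsilyloxy)-3a,4,5,6,7,8-hexahydroazulen-2(3H)-one (C1=C8a enone), via β,γ-unsaturated ketone 19 (not isolated)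
Conditions: pyridinium p-toluenesulfonate, acetone/H2O (10:1), 50 °C; then DBU (cat.), CH2Cl2, rt
Reagents that add atoms: water, O
Why: Mild acid hydrolysis removes the dioxolane while sparing both silyl ethers (the allylic C7 ether is the sensitive one, hence the weak pyridinium acid), and a catalytic amidine base then moves the C8=C8a double bond into conjugation through the C1 dienolate without touching the γ-hydrogen at C3a; the auxiliary diol is recovered.

Step 12
Reactants: 20
Product: 22 (3aR,4S,5R,7R,8aS)-5-(tert-butyldimethylsilyloxy)-4-isopropyl-7-methyl-7-(triethylsilyloxy)-3,3a,4,5,6,7,8,8a-octahydroazulen-2-yl trifluoromethanesulfonate, via lithium enolate 21 (not isolated)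
Conditions: Li (2.2 equiv), NH3(l)/THF, tBuOH (1 equiv), −78 °C; evaporate NH3; PhNTf2, THF, −78 → 0 °C
Reagents that add atoms: N-phenylbis(trifluoromethanesulfonimide), O=S(=O)(N(c1ccccc1)S(=O)(=O)C(F)(F)F)C(F)(F)F
Why: Dissolving-metal reduction of the enone gives the regiodefined C1=C2 lithium enolate, which is trapped as the enol triflate; protonation of the C8a carbanion should occur under product-like control to give the trans ring fusion (H-8a α), and the silyl-capped C7 oxygen cannot deliver a proton from the β face.

Step 13
Reactants: 22
Product: 23 (3aR,4S,5R,7R,8aS)-5-(tert-butyldimethylsilyloxy)-4-isopropyl-2,7-dimethyl-7-(triethylsilyloxy)-3,3a,4,5,6,7,8,8a-octahydroazulene (C1=C2 alkene)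
Conditions: Fe(acac)3 (5 mol%), MeMgBr, THF/N-methylpyrrolidone, −30 → 0 °C
Reagents that add atoms: methylmagnesium bromide, C[Mg]Br
Why: Iron-catalysed cross-coupling of alkenyl triflates with methylmagnesium bromide is fast at low temperature and tolerates silyl ethers; it installs the C2 methyl with the C1=C2 double bond in place.

Step 14
Reactants: 23
Product: 24 (3aR,4S,5R,7R,8aS)-4-isopropyl-2,7-dimethyl-3,3a,4,5,6,7,8,8a-octahydroazulene-5,7-diol (both hydroxyls β)
Conditions: Bu4NF, THF, 50 °C
Reagents that add atoms: none
Why: Fluoride cleaves both silyl ethers at a stage where the only other functional group is a trisubstituted alkene.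

Step 15
Reactants: 25 isovanillic acid
Product: 27 3-(tert-butyldimethylsilyloxy)-4-methoxybenzoic acid, via silyl ester 26 (not isolated)
Conditions: tBuMe2SiCl (2.2 equiv), imidazole, DMF, rt; then AcOH/THF/H2O, rt
Reagents that add atoms: tert-butyldimethylsilyl chloride, CC(C)(C)[Si](C)(C)Cl
Why: Bis-silylation followed by selective hydrolysis of the labile silyl ester leaves the phenol protected, so the acid can be coupled without self-condensation.

Step 16
Reactants: 24; 27
Product: 28 (3aR,4S,5R,7R,8aS)-7-hydroxy-4-isopropyl-2,7-dimethyl-3,3a,4,5,6,7,8,8a-octahydroazulen-5-yl 3-(tert-butyldimethylsilyloxy)-4-methoxybenzoate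
Conditions: EDC·HCl, DMAP, CH2Cl2, rt
Reagents that add atoms: none
Why: Steglich esterification acylates only the secondary C5 hydroxyl; the tertiary C7 hydroxyl does not react under carbodiimide/DMAP conditions.

Step 17
Reactants: 28
Product: 29 (1S,2R,3aR,4S,5R,7R,8aS)-1,2-epoxy-7-hydroxy-4-isopropyl-2,7-dimethyldecahydroazulen-5-yl 3-(tert-butyldimethylsilyloxy)-4-methoxybenzoate (epoxide oxygen β)
Conditions: VO(acac)2 (5 mol%), tBuOOH, CH2Cl2, 0 °C → rt
Reagents that add atoms: tert-butyl hydroperoxide, CC(C)(C)OO
Why: Vanadium-catalysed hydroxyl-directed epoxidation: the C7 hydroxyl (bishomoallylic to C1=C2) binds the metal peroxide and should deliver oxygen to the β face of the trisubstituted alkene; that hydroxyl cannot open the epoxide afterwards because both lie on the same face.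

Step 18
Reactants: 29
Product: 30 (1S,2R,3aR,4S,5R,7R,8aS)-1,2-epoxy-7-hydroxy-4-isopropyl-2,7-dimethyldecahydroazulen-5-yl 3-hydroxy-4-methoxybenzoate (target)
Conditions: Bu4NF, AcOH, THF, 0 °C
Reagents that add atoms: none
Why: A phenolic silyl ether is cleaved by buffered fluoride at 0 °C, conditions under which the epoxide, the tertiary alcohol and the aryl ester should be stable.

Compound list

1 | 1,3-dithiane | C1CSCSC1 | starting material
2 | allyl bromide | C=CCBr | starting material
3 | 3-chloro-2-(chloromethyl)prop-1-ene | C=C(CCl)CCl | starting material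
4 | 2-allyl-1,3-dithiane | C=CCC1SCCCS1 | intermediate
5 | 2-allyl-2-[2-(chloromethyl)prop-2-en-1-yl]-1,3-dithiane | ClCC(=C)CC1(CC=C)SCCCS1 | intermediate
6 | (2R,3R)-butane-2,3-diol | C[C@@H](O)[C@@H](C)O | starting material
7 | (4R,5R)-2-allyl-2-[2-(chloromethyl)prop-2-en-1-yl]-4,5-dimethyl-1,3-dioxolane | ClCC(=C)CC1(CC=C)O[C@H](C)[C@@H](C)O1 | intermediate
8 | acetaldehyde | CC=O | starting material
9 | 4-{[(4R,5R)-2-allyl-4,5-dimethyl-1,3-dioxolan-2-yl]methyl}pent-4-en-2-ol (both carbinol epimers) | CC(O)CC(=C)CC1(CC=C)O[C@H](C)[C@@H](C)O1 | intermediate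
10 | 1-[(2R,3R)-2,3-dimethyl-1,4-dioxaspiro[4.4]non-7-en-7-yl]propan-2-ol (both carbinol epimers) | CC(O)CC1=CCC2(C1)O[C@H](C)[C@@H](C)O2 | intermediate
11 | 1-[(2R,3R)-2,3-dimethyl-1,4-dioxaspiro[4.4]non-7-en-7-yl]propan-2-one | CC(=O)CC1=CCC2(C1)O[C@H](C)[C@@H](C)O2 | intermediate
12 | triethyl{[(Z)-1-((2R,3R)-2,3-dimethyl-1,4-dioxaspiro[4.4]non-7-en-7-yl)prop-1-en-2-yl]oxy}silane | C/C(O[Si](CC)(CC)CC)=C/C1=CCC2(C1)O[C@H](C)[C@@H](C)O2 | intermediate
13 | isobutylmagnesium bromide | CC(C)C[Mg]Br | starting material
14 | 2-chloro-N-methoxy-N-methylacetamide | CON(C)C(=O)CCl | starting material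
15 | 1-chloro-4-methylpentan-2-one | CC(C)CC(=O)CCl | intermediate
16 | (3aS,4S,7S)-4-isopropyl-7-methyl-7-(triethylsilyloxy)-1,3,3a,4,6,7-hexahydroazulene-2,5-dione 2-[(2R,3R)-butane-2,3-diyl] ketal | O=C1C[C@](C)(O[Si](CC)(CC)CC)C=C2CC3(C[C@H]2[C@@H]1C(C)C)O[C@H](C)[C@@H](C)O3 | intermediate
17 | (3aS,4S,5R,7S)-5-hydroxy-4-isopropyl-7-methyl-7-(triethylsilyloxy)-3,3a,4,5,6,7-hexahydroazulen-2(1H)-one (2R,3R)-butane-2,3-diyl ketal | O[C@@H]1C[C@](C)(O[Si](CC)(CC)CC)C=C2CC3(C[C@H]2[C@@H]1C(C)C)O[C@H](C)[C@@H](C)O3 | intermediate
18 | (3aS,4S,5R,7S)-5-(tert-butyldimethylsilyloxy)-4-isopropyl-7-methyl-7-(triethylsilyloxy)-3,3a,4,5,6,7-hexahydroazulen-2(1H)-one (2R,3R)-butane-2,3-diyl ketal | CC(C)(C)[Si](C)(C)O[C@@H]1C[C@](C)(O[Si](CC)(CC)CC)C=C2CC3(C[C@H]2[C@@H]1C(C)C)O[C@H](C)[C@@H](C)O3 | intermediate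
19 | (3aS,4S,5R,7S)-5-(tert-butyldimethylsilyloxy)-4-isopropyl-7-methyl-7-(triethylsilyloxy)-3,3a,4,5,6,7-hexahydroazulen-2(1H)-one (C8=C8a) | CC(C)(C)[Si](C)(C)O[C@@H]1C[C@](C)(O[Si](CC)(CC)CC)C=C2CC(=O)C[C@H]2[C@@H]1C(C)C | intermediate
20 | (3aS,4S,5R,7R)-5-(tert-butyldimethylsilyloxy)-4-isopropyl-7-methyl-7-(triethylsilyloxy)-3a,4,5,6,7,8-hexahydroazulen-2(3H)-one (C1=C8a) | CC(C)(C)[Si](C)(C)O[C@@H]1C[C@](C)(O[Si](CC)(CC)CC)CC2=CC(=O)C[C@H]2[C@@H]1C(C)C | intermediate
21 | lithium (3aR,4S,5R,7R,8aS)-5-(tert-butyldimethylsilyloxy)-4-isopropyl-7-methyl-7-(triethylsilyloxy)-3,3a,4,5,6,7,8,8a-octahydroazulen-2-olate | CC(C)(C)[Si](C)(C)O[C@@H]1C[C@](C)(O[Si](CC)(CC)CC)C[C@H]2[C@@H](CC(O[Li])=C2)[C@@H]1C(C)C | intermediate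
22 | (3aR,4S,5R,7R,8aS)-5-(tert-butyldimethylsilyloxy)-4-isopropyl-7-methyl-7-(triethylsilyloxy)-3,3a,4,5,6,7,8,8a-octahydroazulen-2-yl trifluoromethanesulfonate | CC(C)(C)[Si](C)(C)O[C@@H]1C[C@](C)(O[Si](CC)(CC)CC)C[C@H]2[C@@H](CC(OS(=O)(=O)C(F)(F)F)=C2)[C@@H]1C(C)C | intermediate
23 | (3aR,4S,5R,7R,8aS)-5-(tert-butyldimethylsilyloxy)-4-isopropyl-2,7-dimethyl-7-(triethylsilyloxy)-3,3a,4,5,6,7,8,8a-octahydroazulene | CC(C)(C)[Si](C)(C)O[C@@H]1C[C@](C)(O[Si](CC)(CC)CC)C[C@H]2[C@@H](CC(C)=C2)[C@@H]1C(C)C | intermediate
24 | (3aR,4S,5R,7R,8aS)-4-isopropyl-2,7-dimethyl-3,3a,4,5,6,7,8,8a-octahydroazulene-5,7-diol | O[C@@H]1C[C@](C)(O)C[C@H]2[C@@H](CC(C)=C2)[C@@H]1C(C)C | intermediate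
25 | isovanillic acid (3-hydroxy-4-methoxybenzoic acid) | COc1ccc(C(=O)O)cc1O | starting material
26 | tert-butyldimethylsilyl 3-(tert-butyldimethylsilyloxy)-4-methoxybenzoate | COc1ccc(C(=O)O[Si](C)(C)C(C)(C)C)cc1O[Si](C)(C)C(C)(C)C | intermediate
27 | 3-(tert-butyldimethylsilyloxy)-4-methoxybenzoic acid | COc1ccc(C(=O)O)cc1O[Si](C)(C)C(C)(C)C | intermediate
28 | (3aR,4S,5R,7R,8aS)-7-hydroxy-4-isopropyl-2,7-dimethyl-3,3a,4,5,6,7,8,8a-octahydroazulen-5-yl 3-(tert-butyldimethylsilyloxy)-4-methoxybenzoate | COc1ccc(C(=O)O[C@@H]2C[C@](C)(O)C[C@H]3[C@@H](CC(C)=C3)[C@@H]2C(C)C)cc1O[Si](C)(C)C(C)(C)C | intermediate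
29 | (1S,2R,3aR,4S,5R,7R,8aS)-1,2-epoxy-7-hydroxy-4-isopropyl-2,7-dimethyldecahydroazulen-5-yl 3-(tert-butyldimethylsilyloxy)-4-methoxybenzoate | COc1ccc(C(=O)O[C@@H]2C[C@](C)(O)C[C@H]3[C@@H](C[C@@]4(C)O[C@@H]34)[C@@H]2C(C)C)cc1O[Si](C)(C)C(C)(C)C | intermediate
30 | (1S,2R,3aR,4S,5R,7R,8aS)-1,2-epoxy-7-hydroxy-4-isopropyl-2,7-dimethyldecahydroazulen-5-yl 3-hydroxy-4-methoxybenzoate | COc1ccc(C(=O)O[C@@H]2C[C@](C)(O)C[C@H]3[C@@H](C[C@@]4(C)O[C@@H]34)[C@@H]2C(C)C)cc1O | target

Total step count: 18. Longest linear sequence: 16 steps (steps 1–6, 8–14, 16–18); steps 7 and 15 prepare the two side fragments.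

Steps least certain to work

Step 8 (key step, Proposed new method). The most likely failures are two. The zwitterion formed after the first bond may collapse at C8a to a five-membered ring, or lose its silyl group before the second bond forms, because the diene is not locked s-cis and both ring-closing termini are fully substituted. Weak facial discrimination by the remote ketal auxiliary would halve the throughput.

Step 12. Protonation of the C8a carbanion from the β face would give the cis ring fusion, because the thermodynamic preference for trans fusion in hydroazulenes is small and the β face is the one syn to H-3a.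

Step 17. Oxygen delivery may be poorly face-selective, or may occur on the α face, if the bishomoallylic C7 hydroxyl cannot bring the metal peroxide over the cyclopentene. Fallback from 23, returning at 29:
- N-bromosuccinimide in aqueous THF forms the bromonium ion on the open α face, and water opens it at the tertiary C2 from the β face to give bromohydrin F1.
- K2CO3 in MeOH closes F1 to the β-epoxide F2.
- Bu4NF removes both silyl groups to give epoxy diol F3; the alkoxides lie on the epoxide face and cannot open it.
- Steglich esterification of F3 with 27 gives 29.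

Step 9. Hydride addition syn to the isopropyl group, giving the C5 epimer, is possible because the α face of the carbonyl is flanked by the 1,3-related α-methyl on C7. Fallback from 16, returning at 18:
- HF·pyridine (THF, pyridine, 0 °C) removes the tertiary triethylsilyl group to give β-hydroxy ketone F4.
- Narasaka–Prasad reduction (Et2BOMe, NaBH4, THF/MeOH, −78 °C) gives the 1,3-syn diol F5, that is the 5β-alcohol, because the boron chelate can only span cis oxygens.
- tBuMe2SiCl/imidazole silylates the secondary hydroxyl to give F6.
- Et3SiOTf/2,6-lutidine silylates the tertiary hydroxyl to give 18.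

Further compounds

F1 | step 17 | 1α-bromo-5β-(tert-butyldimethylsilyloxy)-4β-isopropyl-2α,7α-dimethyl-7β-(triethylsilyloxy)decahydroazulen-2β-ol | CC(C)(C)[Si](C)(C)O[C@@H]1C[C@](C)(O[Si](CC)(CC)CC)C[C@H]2[C@@H](C[C@@](C)(O)[C@@H]2Br)[C@@H]1C(C)C
F2 | step 17 | 1β,2β-epoxy-5β-(tert-butyldimethylsilyloxy)-4β-isopropyl-2α,7α-dimethyl-7β-(triethylsilyloxy)decahydroazulene | CC(C)(C)[Si](C)(C)O[C@@H]1C[C@](C)(O[Si](CC)(CC)CC)C[C@H]2[C@@H](C[C@@]3(C)O[C@@H]23)[C@@H]1C(C)C
F3 | step 17 | 1β,2β-epoxy-4β-isopropyl-2α,7α-dimethyldecahydroazulene-5β,7β-diol | O[C@@H]1C[C@](C)(O)C[C@H]2[C@@H](C[C@@]3(C)O[C@@H]23)[C@@H]1C(C)C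
F4 | step 9 | (3aS,4S,7S)-7-hydroxy-4-isopropyl-7-methyl-1,3,3a,4,6,7-hexahydroazulene-2,5-dione 2-[(2R,3R)-butane-2,3-diyl] ketal | O=C1C[C@](C)(O)C=C2CC3(C[C@H]2[C@@H]1C(C)C)O[C@H](C)[C@@H](C)O3
F5 | step 9 | (3aS,4S,5R,7S)-5,7-dihydroxy-4-isopropyl-7-methyl-3,3a,4,5,6,7-hexahydroazulen-2(1H)-one (2R,3R)-butane-2,3-diyl ketal | O[C@@H]1C[C@](C)(O)C=C2CC3(C[C@H]2[C@@H]1C(C)C)O[C@H](C)[C@@H](C)O3
F6 | step 9 | (3aS,4S,5R,7S)-5-(tert-butyldimethylsilyloxy)-7-hydroxy-4-isopropyl-7-methyl-3,3a,4,5,6,7-hexahydroazulen-2(1H)-one (2R,3R)-butane-2,3-diyl ketal | CC(C)(C)[Si](C)(C)O[C@@H]1C[C@](C)(O)C=C2CC3(C[C@H]2[C@@H]1C(C)C)O[C@H](C)[C@@H](C)O3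
A1 | alternative 1 | 6-(tert-butyldimethylsilyloxy)-7-isopropyl-2-[(4-methoxybenzyloxy)methyl]-4-methylcyclohept-3-ene-1-carboxylic acid | OC(=O)[C@@H]1[C@H](C(C)C)[C@H](O[Si](C)(C)C(C)(C)C)CC(C)=C[C@@H]1COCc2ccc(OC)cc2
A2 | alternative 2 | 4-(tert-butyldimethylsilyloxy)-3-isopropyl-6-methyl-6-(triethylsilyloxy)nona-1,2-dien-8-yne | C#CC[C@@](C)(O[Si](CC)(CC)CC)C[C@@H](O[Si](C)(C)C(C)(C)C)C(C(C)C)=C=C
A3 | alternative 2 | 5-(tert-butyldimethylsilyloxy)-4-isopropyl-7-methyl-7-(triethylsilyloxy)-5,6,7,8-tetrahydroazulen-2(3H)-one | O=C1C=C2C[C@@](C)(O[Si](CC)(CC)CC)C[C@@H](O[Si](C)(C)C(C)(C)C)C(C(C)C)=C2C1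
A4 | alternative 3 | 3-methyl-2-[3-methyl-5-(2-methylprop-2-en-1-yl)cyclopent-3-en-1-yl]butanal | O=C[C@@H](C(C)C)[C@@H]1CC(C)=C[C@H]1CC(C)=C
A5 | alternative 3 | 4-isopropyl-2-methyl-7-methylene-3,3a,4,5,6,7,8,8a-octahydroazulen-5-ol | O[C@@H]1CC(=C)C[C@H]2[C@@H](CC(C)=C2)[C@@H]1C(C)C
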